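The seven-membered carbocycle (C1, C5, C6, C7, C8, C9, C10) is disconnected at C7–C8. With C9 as a ketone and C5=C6 as an alkene, C9, C8 and C7 are the carbonyl, α- and β-carbons of a Claisen product. The precursor is therefore a 2-methylenetetrahydrofuran whose ring oxygen links C9 to C5 and whose C5 carries the E-alkenyl chain C6=C7–C11–C12; it is made from a γ-lactone by titanium methylenation. Heating triggers one [3,3] shift that forms C7–C8, cleaves C5–O, turns the heterocycle into the cyclohept-4-enone, relays the C5 configuration to C7 and leaves C5=C6 in place for the trans C5/C6 dioxygenation.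

Key step: step 14

Atom labels (used throughout): C1 tertiary carbinol bearing the C2–C4 acyl chain; C5 ester carbinol; C6 lactone O–CH; C7 lactone C–CH; C8 CH2; C9 secondary carbinol; C10 CHMe; C11, C12, C13 lactone α-carbon, carbonyl and exocyclic methylene.

Design remark: the C12 oxygen is carried as a 4-methoxybenzyl ether and the C1 oxygen as a triethylsilyl ether. A silyl ether on C12 could later be removed only with fluoride, which would also strip the triethylsilyl ethers and place an alkoxide next to the epoxide; the benzylic ether leaves with DDQ under neutral conditions.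

Assumption: enol borinates of methyl ketones made with (−)-Ipc2BCl are taken to attack the Re face of acetaldehyde, the sense opposite to that of the allylboranes carrying the same ligands.

**Route**

Step 1
Reactants: 1 methyl (S)-3-hydroxy-2-methylpropanoate
Product: 2 methyl (S)-3-[(tert-butyldimethylsilyl)oxy]-2-methylpropanoate
Conditions: TBSCl, imidazole, CH2Cl2, 0 °C → rt
Reagents that add atoms: tert-butyldimethylsilyl chloride, CC(C)(C)[Si](C)(C)Cl
Why: Imidazole-promoted silyl ether formation masks the C9 oxygen with a group that does not chelate magnesium and leaves the C10 stereocentre untouched.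

Step 2
Reactants: 2 methyl (S)-3-[(tert-butyldimethylsilyl)oxy]-2-methylpropanoate
Product: 3 (S)-3-[(tert-butyldimethylsilyl)oxy]-2-methylpropanal
Conditions: i-Bu2AlH, CH2Cl2, −78 °C; aq. sodium potassium tartrate
Reagents that add atoms: none
Why: Partial ester reduction with i-Bu2AlH stops at the aluminium hemiacetal at −78 °C, and the aldehyde (future C1) should keep its α-configuration when used at once.

Step 3
Reactants: 4 prop-2-en-1-ol
Product: 5 3-(methoxymethoxy)prop-1-ene
Conditions: MOMCl, i-Pr2NEt, CH2Cl2, 0 °C → rt; distillation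
Reagents that add atoms: chloromethyl methyl ether, COCCl
Why: O-Alkylation of the alcohol with the chloromethyl ether under amine base (Williamson-type acetal formation) gives the allyl ether needed for the alkoxyallylboration.

Step 4
Reactants: 3 (S)-3-[(tert-butyldimethylsilyl)oxy]-2-methylpropanal; 5 3-(methoxymethoxy)prop-1-ene
Product: 7 (2S,3R,4R)-1-[(tert-butyldimethylsilyl)oxy]-4-(methoxymethoxy)-2-methylhex-5-en-3-ol, via allylborane 6 (not isolated)
Conditions: s-BuLi, THF, −78 °C; (−)-Ipc2BOMe; BF3·OEt2; then 3, −78 °C; NaOH, H2O2, 0 °C → rt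
Reagents that add atoms: none
Why: Brown alkoxyallylboration, in which the (Z)-γ-alkoxyallylborane adds through a closed chair transition state to the Si face of the aldehyde under control of the (−)-isopinocampheyl ligands, which sets the C5 ether stereocentre as R together with a syn C1 carbinol that is oxidised later.

Step 5
Reactants: 8 but-3-en-1-ol
Product: 9 1-[(but-3-en-1-yloxy)methyl]-4-methoxybenzene
Conditions: NaH, 4-methoxybenzyl chloride, Bu4NI (cat.), THF/DMF, 0 °C → rt
Reagents that add atoms: 4-methoxybenzyl chloride, COc1ccc(CCl)cc1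
Why: Williamson ether synthesis protects the future C12 oxygen as an ether that tolerates titanium methylenation and is later removed oxidatively.

Step 6
Reactants: 7 (2S,3R,4R)-1-[(tert-butyldimethylsilyl)oxy]-4-(methoxymethoxy)-2-methylhex-5-en-3-ol; 9 1-[(but-3-en-1-yloxy)methyl]-4-methoxybenzene
Product: 10 (2S,3R,4R,5E)-1-[(tert-butyldimethylsilyl)oxy]-4-(methoxymethoxy)-8-[(4-methoxybenzyl)oxy]-2-methyloct-5-en-3-ol
Conditions: 9 (3 equiv), second-generation Grubbs catalyst (5 mol %), CH2Cl2, 40 °C; E isomer purified by chromatography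
Reagents that add atoms: none
Why: Olefin cross-metathesis of the allylic-ether terminal alkene with an excess of the unhindered homoallylic ether should give the C6=C7 alkene with the usual E preference, which the later chirality transfer requires.

Step 7
Reactants: 10 (2S,3R,4R,5E)-1-[(tert-butyldimethylsilyl)oxy]-4-(methoxymethoxy)-8-[(4-methoxybenzyl)oxy]-2-methyloct-5-en-3-ol
Product: 11 (2S,4R,5E)-1-[(tert-butyldimethylsilyl)oxy]-4-(methoxymethoxy)-8-[(4-methoxybenzyl)oxy]-2-methyloct-5-en-3-one
Conditions: Dess–Martin periodinane, NaHCO3, CH2Cl2, 0 °C → rt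
Reagents that add atoms: none
Why: Dess–Martin oxidation under buffered neutral conditions should give the α-alkoxy-β,γ-unsaturated C1 ketone without epimerising C5 or C10 and without moving the alkene into conjugation.

Step 8
Reactants: 11 (2S,4R,5E)-1-[(tert-butyldimethylsilyl)oxy]-4-(methoxymethoxy)-8-[(4-methoxybenzyl)oxy]-2-methyloct-5-en-3-one; 12 vinylmagnesium bromide
Product: 13 (2S,3S,4R,5E)-1-[(tert-butyldimethylsilyl)oxy]-3-ethenyl-4-(methoxymethoxy)-8-[(4-methoxybenzyl)oxy]-2-methyloct-5-en-3-ol
Conditions: MgBr2·OEt2, CH2Cl2, −78 °C; CH2=CHMgBr (THF), −78 °C; aq. NH4Cl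
Reagents that add atoms: none
Why: Chelation-controlled (Cram chelate) Grignard addition, in which magnesium bridges the C1 carbonyl and the C5 acetal oxygen and the vinyl group enters from the side of the C5 hydrogen, sets the C1 carbinol, the C9 silyl ether being too poor a donor to compete.

Step 9
Reactants: 13 (2S,3S,4R,5E)-1-[(tert-butyldimethylsilyl)oxy]-3-ethenyl-4-(methoxymethoxy)-8-[(4-methoxybenzyl)oxy]-2-methyloct-5-en-3-ol
Product: 14 (2S,3S,4R,5E)-3-ethenyl-4-(methoxymethoxy)-8-[(4-methoxybenzyl)oxy]-2-methyloct-5-ene-1,3-diol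
Conditions: CSA (10 mol %), MeOH/CH2Cl2, 0 °C
Reagents that add atoms: none
Why: Acid-catalysed methanolysis removes the primary silyl ether selectively, since the acetal, the benzylic ether and the tertiary allylic alcohol should be stable at 0 °C.

Step 10
Reactants: 14 (2S,3S,4R,5E)-3-ethenyl-4-(methoxymethoxy)-8-[(4-methoxybenzyl)oxy]-2-methyloct-5-ene-1,3-diol
Product: 15 (2R,3S,4R,5E)-3-ethenyl-3-hydroxy-4-(methoxymethoxy)-8-[(4-methoxybenzyl)oxy]-2-methyloct-5-enoic acid
Conditions: TEMPO (20 mol %), PhI(OAc)2, MeCN/H2O, rt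
Reagents that add atoms: water, O
Why: Nitroxyl-catalysed oxidation with PhI(OAc)2 in aqueous acetonitrile takes the primary C9 alcohol through the aldehyde hydrate to the acid and leaves the tertiary alcohol and the alkenes alone.

Step 11
Reactants: 15 (2R,3S,4R,5E)-3-ethenyl-3-hydroxy-4-(methoxymethoxy)-8-[(4-methoxybenzyl)oxy]-2-methyloct-5-enoic acid
Product: 16 (2R,3S,4R,5E)-3-ethenyl-4-(methoxymethoxy)-8-[(4-methoxybenzyl)oxy]-2-methyl-3-[(triethylsilyl)oxy]oct-5-enoic acid
Conditions: TESOTf, 2,6-lutidine, CH2Cl2, −78 → 0 °C; aqueous work-up (K2CO3, MeOH/H2O, brief)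
Reagents that add atoms: triethylsilyl triflate, CC[Si](CC)(CC)OS(=O)(=O)C(F)(F)F
Why: Silylation with the triflate caps the hindered tertiary C1 hydroxyl, which would otherwise capture the acetal carbon in the next step and direct the later epoxidation to the wrong face, while the silyl ester formed on the acid is hydrolysed on work-up.

Step 12
Reactants: 16 (2R,3S,4R,5E)-3-ethenyl-4-(methoxymethoxy)-8-[(4-methoxybenzyl)oxy]-2-methyl-3-[(triethylsilyl)oxy]oct-5-enoic acid
Product: 18 (3R,4S,5R)-4-ethenyl-5-{(1E)-4-[(4-methoxybenzyl)oxy]but-1-en-1-yl}-3-methyl-4-[(triethylsilyl)oxy]oxolan-2-one, via hydroxy acid 17 (not isolated)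
Conditions: TMSOTf, 2,2′-bipyridyl, CH2Cl2, 0 °C; H2O; then PPTS (cat.), PhMe, 40 °C
Reagents that add atoms: none
Why: Lewis-acid cleavage of the methoxymethyl ether through a pyridinium methyl ether that water hydrolyses frees the C5 hydroxyl under conditions that should spare triethylsilyl and benzylic ethers, and the γ-hydroxy acid then closes by acid-catalysed lactonisation, helped by the fully substituted C1.

Step 13
Reactants: 18 (3R,4S,5R)-4-ethenyl-5-{(1E)-4-[(4-methoxybenzyl)oxy]but-1-en-1-yl}-3-methyl-4-[(triethylsilyl)oxy]oxolan-2-one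
Product: 19 (3S,4S,5R)-4-ethenyl-5-{(1E)-4-[(4-methoxybenzyl)oxy]but-1-en-1-yl}-3-methyl-2-methylidene-4-[(triethylsilyl)oxy]oxolane
Conditions: Cp2TiMe2 (3 equiv), PhMe, 75 °C, dark; filtration through basic alumina (hexane/Et3N)
Reagents that add atoms: dimethyltitanocene Cp2TiMe2, [CH3-].[CH3-].[Ti+4].c1cc[cH-]c1.c1cc[cH-]c1
Why: Petasis methylenation, in which thermally formed Cp2Ti=CH2 converts the lactone carbonyl into the exocyclic enol ether (C9=C8) through an oxatitanacyclobutane without acid or base, so that C10 and the silyl ether are not at risk.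

Step 14
Reactants: 19 (3S,4S,5R)-4-ethenyl-5-{(1E)-4-[(4-methoxybenzyl)oxy]but-1-en-1-yl}-3-methyl-2-methylidene-4-[(triethylsilyl)oxy]oxolane
Product: 20 (2R,3R,6R)-3-ethenyl-6-{2-[(4-methoxybenzyl)oxy]ethyl}-2-methyl-3-[(triethylsilyl)oxy]cyclohept-4-en-1-one
Conditions: PhMe (0.02 M), i-Pr2NEt (0.1 equiv), base-washed sealed tube, 170 °C
Reagents that add atoms: none
Why: Concerted thermal [3,3] sigmatropic (Claisen) shift of the allyl vinyl ether C8=C9–O–C5–C6=C7 held in the five-membered ring, the closest known reaction type being the Claisen ring enlargement of 2-methylene-5-vinyltetrahydrofurans to cyclohept-4-enones. The seven-membered carbocycle (C9, C10, C1, C5, C6, C7, C8) is closed pericyclically by suprafacial C7–C8 bond formation while C5–O breaks, the six reacting atoms forming a chair bridged by C10–C1 as in an 8-oxabicyclo[3.2.1]octane, so the closure is a two-carbon ring enlargement and not an exo or endo cyclisation of a tether. Because the bridge must be axial on C5, the new ring alkene C5=C6 can only be cis, and the boat array is excluded because it would turn the two ends of the bridge to opposite sides. The new stereocentre C7 is controlled by the C5 configuration and the E geometry of C6=C7, the CH2CH2OPMB chain lying equatorial on the chair, while C10 and C1 pass through unchanged. The step needs chemoselectivity over Cope-type shifts open to the C1 vinyl group and over migration of the exocyclic double bond into the ring; the first is secured in the substrate by the weaker allylic C5–O bond and the carbonyl-forming driving force at the lowest workable temperature, the second by the amine additive and base-washed glass.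

Step 15
Reactants: 20 (2R,3R,6R)-3-ethenyl-6-{2-[(4-methoxybenzyl)oxy]ethyl}-2-methyl-3-[(triethylsilyl)oxy]cyclohept-4-en-1-one
Product: 21 (1R,2S,3R,6R)-3-ethenyl-6-{2-[(4-methoxybenzyl)oxy]ethyl}-2-methyl-3-[(triethylsilyl)oxy]cyclohept-4-en-1-ol
Conditions: (S)-2-methyl-CBS-oxazaborolidine (0.5 equiv), catecholborane, PhMe, −78 → −40 °C; MeOH, aq. NaOH
Reagents that add atoms: none
Why: Corey–Bakshi–Shibata reduction, in which the (S)-oxazaborolidine binds the carbonyl lone pair on the side of the C8 methylene and delivers hydride under catalyst control to give the 9R carbinol (hydroxyl trans to the C10 methyl), catecholborane not hydroborating the alkenes at this temperature.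

Step 16
Reactants: 21 (1R,2S,3R,6R)-3-ethenyl-6-{2-[(4-methoxybenzyl)oxy]ethyl}-2-methyl-3-[(triethylsilyl)oxy]cyclohept-4-en-1-ol
Product: 22 epoxy alcohol: the C5–C6 epoxide of 21 with the epoxide oxygen on the face of the C9 hydroxyl and the C1 vinyl group and anti to the C1 silyloxy group and the C7 chain
Conditions: mCPBA, NaHCO3, CH2Cl2, 0 °C
Reagents that add atoms: 3-chloroperoxybenzoic acid, OOC(=O)c1cccc(Cl)c1
Why: Prilezhaev epoxidation of the only nucleophilic alkene, the peracid approaching C5=C6 from the face opposite the allylic C1 silyloxy group and the C7 side chain and hydrogen-bonding to the C9 hydroxyl on that same face, which sets C5 and C6; the hindered, electron-poor vinyl group should not compete.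

Step 17
Reactants: 22 epoxy alcohol
Product: 23 9-O-triethylsilyl ether of 22
Conditions: TESCl, imidazole, DMAP (cat.), CH2Cl2, rt
Reagents that add atoms: chlorotriethylsilane, CC[Si](Cl)(CC)CC
Why: Routine silylation of the secondary C9 hydroxyl keeps it from being oxidised in step 20 and acylated in step 23.

Step 18
Reactants: 23 9-O-triethylsilyl ether of 22
Product: 24 Markovnikov hydrate of 23, in which C1 carries a 1-hydroxyethyl group (both C2 epimers)
Conditions: Co(acac)2 (20 mol %), PhSiH3, O2 (1 atm), THF, rt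
Reagents that add atoms: dioxygen, O=O
Why: Mukaiyama hydration (hydrogen-atom transfer to the terminal carbon, trapping of the secondary C2 radical by O2) places oxygen on C2 of the only remaining alkene under neutral conditions that spare the epoxide and the ethers, and both C2 epimers converge on oxidation.

Step 19
Reactants: 24 Markovnikov hydrate of 23
Product: 25 diol with the C2 carbinol and a free C12 primary alcohol
Conditions: DDQ, CH2Cl2/pH 7 buffer, 0 °C → rt
Reagents that add atoms: none
Why: Oxidative cleavage of the 4-methoxybenzyl ether with DDQ in wet solvent frees the C12 alcohol without fluoride or acid, so that both silyl ethers and the epoxide persist.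

Step 20
Reactants: 25 diol with the C2 carbinol and a free C12 primary alcohol
Product: 26 keto aldehyde with a C1 acetyl group and a C12 aldehyde
Conditions: Dess–Martin periodinane (3 equiv), NaHCO3, CH2Cl2, rt
Reagents that add atoms: none
Why: Dess–Martin oxidation converts the C2 carbinol and the C12 primary alcohol in one operation into the methyl ketone and the aldehyde under buffered conditions.

Step 21
Reactants: 26 keto aldehyde
Product: 27 keto enal in which C11 carries the exocyclic methylene C13 (2-substituted acrolein)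
Conditions: Eschenmoser's salt, Et3N, CH2Cl2, rt
Reagents that add atoms: dimethylmethylideneammonium iodide, C=[N+](C)C.[I-]
Why: α-Methylenation of the aldehyde by a Mannich reaction with Eschenmoser's salt followed by amine-induced β-elimination of dimethylamine installs C13, the hindered methyl ketone not being enolised by triethylamine.

Step 22
Reactants: 27 keto enal
Product: 29 hydroxy lactone: cis-fused α-methylene-γ-lactone (oxygen on C6) with a free C5 hydroxyl, C1 acetyl and triethylsilyl ethers on C1 and C9, via acrylic acid 28 (not isolated)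
Conditions: NaClO2, NaH2PO4, 2-methyl-2-butene, t-BuOH/H2O, 0 °C → rt; then CSA (cat.), CH2Cl2, rt
Reagents that add atoms: sodium chlorite NaClO2, [Na+].[O-]Cl=O
Why: Pinnick oxidation turns the enal into the acrylic acid, whose carboxyl group opens the epoxide at C6 by acid-catalysed anti 5-exo attack from the face of the C7 chain, giving the cis-fused lactone with inversion at C6 and the C5 hydroxyl with retention.

Step 23
Reactants: 29 hydroxy lactone; 30 (S)-2-methylbutanoic acid
Product: 32 C5 (S)-2-methylbutanoate of 29, via mixed anhydride 31 (not isolated)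
Conditions: 30, 2,4,6-trichlorobenzoyl chloride, Et3N, THF, rt; then 29, DMAP, PhMe, 40 °C
Reagents that add atoms: none
Why: Yamaguchi esterification, in which the mixed anhydride and DMAP acylate the hindered C5 hydroxyl without passing through a ketene, so that the S centre of the acid is kept.

Step 24
Reactants: 32 C5 (S)-2-methylbutanoate of 29; 33 acetaldehyde
Product: 35 1,9-bis-O-triethylsilyl ether of the target, via enol borinate 34 (not isolated)
Conditions: (−)-Ipc2BCl, Et3N, Et2O, −78 → 0 °C; MeCHO, −78 → −20 °C; pH 7 buffer, MeOH, H2O2, 0 °C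
Reagents that add atoms: none
Why: Paterson boron aldol reaction, in which the methyl ketone is enolised on its only enolisable side and the enol diisopinocampheylborinate adds to the Re face of acetaldehyde under reagent control to set the 4S carbinol.

Step 25
Reactants: 35 1,9-bis-O-triethylsilyl ether of the target
Product: 36 CNP0291806.1
Conditions: HF·pyridine, pyridine, THF, 0 °C → rt
Reagents that add atoms: none
Why: Fluoride-mediated cleavage of both triethylsilyl ethers under buffered, mildly acidic conditions in which the β-hydroxy ketone, the two esters and the α-methylene lactone should persist.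

**Compound list**

1 | methyl (S)-3-hydroxy-2-methylpropanoate | OC[C@H](C)C(=O)OC | starting material
2 | methyl (S)-3-[(tert-butyldimethylsilyl)oxy]-2-methylpropanoate | CC(C)(C)[Si](C)(C)OC[C@H](C)C(=O)OC | intermediate
3 | (S)-3-[(tert-butyldimethylsilyl)oxy]-2-methylpropanal | CC(C)(C)[Si](C)(C)OC[C@H](C)C=O | intermediate
4 | prop-2-en-1-ol | C=CCO | starting material
5 | 3-(methoxymethoxy)prop-1-ene | C=CCOCOC | intermediate
6 | (Z)-[3-(methoxymethoxy)prop-2-en-1-yl]bis[(−)-isopinocampheyl]borane | COCO/C=C\CB([C@@H]1C[C@@H]2C[C@H]([C@H]1C)C2(C)C)[C@@H]1C[C@@H]2C[C@H]([C@H]1C)C2(C)C | intermediate (not isolated)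
7 | (2S,3R,4R)-1-[(tert-butyldimethylsilyl)oxy]-4-(methoxymethoxy)-2-methylhex-5-en-3-ol | CC(C)(C)[Si](C)(C)OC[C@H](C)[C@@H](O)[C@H](OCOC)C=C | intermediate
8 | but-3-en-1-ol | C=CCCO | starting material
9 | 1-[(but-3-en-1-yloxy)methyl]-4-methoxybenzene | C=CCCOCc1ccc(OC)cc1 | intermediate
10 | (2S,3R,4R,5E)-1-[(tert-butyldimethylsilyl)oxy]-4-(methoxymethoxy)-8-[(4-methoxybenzyl)oxy]-2-methyloct-5-en-3-ol | CC(C)(C)[Si](C)(C)OC[C@H](C)[C@@H](O)[C@H](OCOC)/C=C/CCOCc1ccc(OC)cc1 | intermediate
11 | (2S,4R,5E)-1-[(tert-butyldimethylsilyl)oxy]-4-(methoxymethoxy)-8-[(4-methoxybenzyl)oxy]-2-methyloct-5-en-3-one | CC(C)(C)[Si](C)(C)OC[C@H](C)C(=O)[C@H](OCOC)/C=C/CCOCc1ccc(OC)cc1 | intermediate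
12 | vinylmagnesium bromide | C=C[Mg]Br | starting material
13 | (2S,3S,4R,5E)-1-[(tert-butyldimethylsilyl)oxy]-3-ethenyl-4-(methoxymethoxy)-8-[(4-methoxybenzyl)oxy]-2-methyloct-5-en-3-ol | CC(C)(C)[Si](C)(C)OC[C@H](C)[C@@](O)(C=C)[C@H](OCOC)/C=C/CCOCc1ccc(OC)cc1 | intermediate
14 | (2S,3S,4R,5E)-3-ethenyl-4-(methoxymethoxy)-8-[(4-methoxybenzyl)oxy]-2-methyloct-5-ene-1,3-diol | OC[C@H](C)[C@@](O)(C=C)[C@H](OCOC)/C=C/CCOCc1ccc(OC)cc1 | intermediate
15 | (2R,3S,4R,5E)-3-ethenyl-3-hydroxy-4-(methoxymethoxy)-8-[(4-methoxybenzyl)oxy]-2-methyloct-5-enoic acid | OC(=O)[C@H](C)[C@@](O)(C=C)[C@H](OCOC)/C=C/CCOCc1ccc(OC)cc1 | intermediate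
16 | (2R,3S,4R,5E)-3-ethenyl-4-(methoxymethoxy)-8-[(4-methoxybenzyl)oxy]-2-methyl-3-[(triethylsilyl)oxy]oct-5-enoic acid | OC(=O)[C@H](C)[C@@](O[Si](CC)(CC)CC)(C=C)[C@H](OCOC)/C=C/CCOCc1ccc(OC)cc1 | intermediate
17 | (2R,3S,4R,5E)-3-ethenyl-4-hydroxy-8-[(4-methoxybenzyl)oxy]-2-methyl-3-[(triethylsilyl)oxy]oct-5-enoic acid | OC(=O)[C@H](C)[C@@](O[Si](CC)(CC)CC)(C=C)[C@H](O)/C=C/CCOCc1ccc(OC)cc1 | intermediate (not isolated)
18 | (3R,4S,5R)-4-ethenyl-5-{(1E)-4-[(4-methoxybenzyl)oxy]but-1-en-1-yl}-3-methyl-4-[(triethylsilyl)oxy]oxolan-2-one | O=C1O[C@H](/C=C/CCOCc2ccc(OC)cc2)[C@](O[Si](CC)(CC)CC)(C=C)[C@H]1C | intermediate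
19 | (3S,4S,5R)-4-ethenyl-5-{(1E)-4-[(4-methoxybenzyl)oxy]but-1-en-1-yl}-3-methyl-2-methylidene-4-[(triethylsilyl)oxy]oxolane (key-step precursor) | C=C1O[C@H](/C=C/CCOCc2ccc(OC)cc2)[C@](O[Si](CC)(CC)CC)(C=C)[C@H]1C | intermediate
20 | (2R,3R,6R)-3-ethenyl-6-{2-[(4-methoxybenzyl)oxy]ethyl}-2-methyl-3-[(triethylsilyl)oxy]cyclohept-4-en-1-one (key-step product) | O=C1C[C@@H](CCOCc2ccc(OC)cc2)C=C[C@](O[Si](CC)(CC)CC)(C=C)[C@H]1C | intermediate
21 | (1R,2S,3R,6R)-3-ethenyl-6-{2-[(4-methoxybenzyl)oxy]ethyl}-2-methyl-3-[(triethylsilyl)oxy]cyclohept-4-en-1-ol | O[C@@H]1C[C@@H](CCOCc2ccc(OC)cc2)C=C[C@](O[Si](CC)(CC)CC)(C=C)[C@H]1C | intermediate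
22 | epoxy alcohol: C5–C6 epoxide of 21, oxygen syn to C9–OH and the C1 vinyl group, anti to C1–OSiEt3 and the C7 chain | O[C@@H]1C[C@@H](CCOCc3ccc(OC)cc3)[C@@H]2O[C@@H]2[C@](O[Si](CC)(CC)CC)(C=C)[C@H]1C | intermediate
23 | 9-O-triethylsilyl ether of 22 | CC[Si](CC)(CC)O[C@@H]1C[C@@H](CCOCc3ccc(OC)cc3)[C@@H]2O[C@@H]2[C@](O[Si](CC)(CC)CC)(C=C)[C@H]1C | intermediate
24 | Markovnikov hydrate of 23 (C1 1-hydroxyethyl, both C2 epimers) | CC[Si](CC)(CC)O[C@@H]1C[C@@H](CCOCc3ccc(OC)cc3)[C@@H]2O[C@@H]2[C@](O[Si](CC)(CC)CC)(C(C)O)[C@H]1C | intermediate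
25 | diol: C2 carbinol (both epimers) and C12 primary alcohol | CC[Si](CC)(CC)O[C@@H]1C[C@@H](CCO)[C@@H]2O[C@@H]2[C@](O[Si](CC)(CC)CC)(C(C)O)[C@H]1C | intermediate
26 | keto aldehyde: C1 acetyl, C12 aldehyde | CC[Si](CC)(CC)O[C@@H]1C[C@@H](CC=O)[C@@H]2O[C@@H]2[C@](O[Si](CC)(CC)CC)(C(C)=O)[C@H]1C | intermediate
27 | keto enal: C11 methylidene aldehyde, C1 acetyl | CC[Si](CC)(CC)O[C@@H]1C[C@@H](C(=C)C=O)[C@@H]2O[C@@H]2[C@](O[Si](CC)(CC)CC)(C(C)=O)[C@H]1C | intermediate
28 | acrylic acid: C12 carboxylic acid of 27 | CC[Si](CC)(CC)O[C@@H]1C[C@@H](C(=C)C(=O)O)[C@@H]2O[C@@H]2[C@](O[Si](CC)(CC)CC)(C(C)=O)[C@H]1C | intermediate (not isolated)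
29 | hydroxy lactone: cis-fused α-methylene-γ-lactone, free C5–OH, C1 acetyl, C1 and C9 OSiEt3 | C=C1C(=O)O[C@@H]2[C@H]1C[C@@H](O[Si](CC)(CC)CC)[C@H](C)[C@@](O[Si](CC)(CC)CC)(C(C)=O)[C@H]2O | intermediate
30 | (S)-2-methylbutanoic acid | OC(=O)[C@@H](C)CC | starting material
31 | (S)-2-methylbutanoic 2,4,6-trichlorobenzoic anhydride | O=C(OC(=O)c1c(Cl)cc(Cl)cc1Cl)[C@@H](C)CC | intermediate (not isolated)
32 | C5 (S)-2-methylbutanoate of 29 | C=C1C(=O)O[C@@H]2[C@H]1C[C@@H](O[Si](CC)(CC)CC)[C@H](C)[C@@](O[Si](CC)(CC)CC)(C(C)=O)[C@H]2OC(=O)[C@@H](C)CC | intermediate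
33 | acetaldehyde | CC=O | starting material
34 | enol bis[(−)-isopinocampheyl]borinate of 32 | C=C1C(=O)O[C@@H]2[C@H]1C[C@@H](O[Si](CC)(CC)CC)[C@H](C)[C@@](O[Si](CC)(CC)CC)(C(=C)OB([C@@H]3C[C@@H]4C[C@H]([C@H]3C)C4(C)C)[C@@H]3C[C@@H]4C[C@H]([C@H]3C)C4(C)C)[C@H]2OC(=O)[C@@H](C)CC | intermediate (not isolated)
35 | 1,9-bis-O-triethylsilyl ether of the target | C=C1C(=O)O[C@@H]2[C@H]1C[C@@H](O[Si](CC)(CC)CC)[C@H](C)[C@@](O[Si](CC)(CC)CC)(C(=O)C[C@H](C)O)[C@H]2OC(=O)[C@@H](C)CC | intermediate
36 | CNP0291806.1: (1S,4S,5S,6R,7S,9R,10S) in the atom labels above, C5 (S)-2-methylbutanoate, C1 (3S)-3-hydroxybutanoyl, cis-fused α-methylene-γ-lactone | C=C1C(=O)O[C@@H]2[C@H]1C[C@@H](O)[C@H](C)[C@@](O)(C(=O)C[C@H](C)O)[C@H]2OC(=O)[C@@H](C)CC | target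

**Step count**

Total: 25 steps. Longest linear sequence: 23 steps (steps 1, 2, 4 and 6–25); steps 3 and 5 prepare the two side reagents.

**Steps most likely to fail**

Step 14. At the temperature the shift needs, the allyl vinyl ether may be lost before it rearranges: the exocyclic double bond can migrate into the ring under traces of acid (which also erases C10), the enol ether can hydrolyse during isolation, and a Cope-type shift through the C1 vinyl group can compete. The fallback sets out from lactone 18 and comes back at ketone 20, and it replaces carbonyl methylenation by alkyne hydroalkoxylation so that the enol ether is never handled. Reduction of 18 with i-Bu2AlH (CH2Cl2, −78 °C) should give the lactol F1. Ohira–Bestmann homologation of its open hydroxy aldehyde form (dimethyl (1-diazo-2-oxopropyl)phosphonate, K2CO3, MeOH) should give the pent-4-yn-1-ol F2. A catalytic amount of MeLi in phenetole at 150–180 °C (microwave) then brings about 5-exo-dig addition of the C5 alkoxide to the alkyne, so that 19 is formed under basic conditions at the rearrangement temperature and passes on to 20 in the same vessel.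

Step 24. Facial discrimination of the small aldehyde by the enol borinate may be poor, since methyl ketone enolates of this ligand give only moderate induction and the influence of the remote ring stereocentres is unknown; the result would be a mixture of C4 epimers. The fallback sets out from ketone 32 and comes back at 35, and it moves stereocontrol from a chiral boron enolate to a chiral Lewis acid acting on the aldehyde. Soft enolisation (TMSOTf, Et3N, CH2Cl2, −78 °C) should give the trimethylsilyl enol ether F3. A Mukaiyama aldol reaction of F3 with acetaldehyde follows, promoted by an N-tosyl-tryptophan-derived B-butyl oxazaborolidinone (the enantiomer that exposes the Re face of the aldehyde) in EtCN at −78 °C. Mild aqueous acid cleaves the silyl aldolate and should deliver 35.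

Step 16. Facial selectivity of the epoxidation may be poor or reversed, the peracid attacking the lower face of C5=C6 next to the C7 chain, which would lead to the wrong C5/C6 diastereomer. The fallback sets out from alcohol 21 and comes back at 23, and it forms the epoxide by closure of a bromohydrin, which places the oxygen on the face opposite to the one the electrophile takes. Silylation first (TESCl, imidazole, CH2Cl2) gives the bis(triethylsilyl) ether F4, so that the C9 hydroxyl cannot capture the bromonium ion. NBS in aqueous THF at 0 °C then gives the trans bromohydrin F5 by anti attack of water on the bromonium ion formed on the face electrophiles prefer. K2CO3 in MeOH closes F5 to the epoxide on the opposite face, which is 23.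

**Further compounds**

F1 | step 14 | lactol from 18: (3R,4S,5R)-4-ethenyl-5-{(1E)-4-[(4-methoxybenzyl)oxy]but-1-en-1-yl}-3-methyl-4-[(triethylsilyl)oxy]oxolan-2-ol (both anomers) | OC1O[C@H](/C=C/CCOCc2ccc(OC)cc2)[C@](O[Si](CC)(CC)CC)(C=C)[C@H]1C
F2 | step 14 | alkynol: C9≡C8 terminal alkyne on C10, free C5 hydroxyl, C1 OSiEt3 and vinyl, E-alkenyl chain | C#C[C@H](C)[C@@](O[Si](CC)(CC)CC)(C=C)[C@H](O)/C=C/CCOCc1ccc(OC)cc1
F3 | step 24 | trimethylsilyl enol ether of ketone 32 (C2=C3) | C=C1C(=O)O[C@@H]2[C@H]1C[C@@H](O[Si](CC)(CC)CC)[C@H](C)[C@@](O[Si](CC)(CC)CC)(C(=C)O[Si](C)(C)C)[C@H]2OC(=O)[C@@H](C)CC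
F4 | step 16 | 9-O-triethylsilyl ether of 21 | CC[Si](CC)(CC)O[C@@H]1C[C@@H](CCOCc2ccc(OC)cc2)C=C[C@](O[Si](CC)(CC)CC)(C=C)[C@H]1C
F5 | step 16 | trans bromohydrin of F4 (C6 hydroxyl on the upper face, C5 bromine on the lower face; the regioisomer closes to the same epoxide) | CC[Si](CC)(CC)O[C@@H]1C[C@@H](CCOCc2ccc(OC)cc2)[C@H](O)[C@@H](Br)[C@](O[Si](CC)(CC)CC)(C=C)[C@H]1C
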